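**Strategy**

The route rests on cutting ring B (C1–C8–C7–C6–C5–C9) at C1–C8 and C6–C7 by a Diels–Alder disconnection. It exploits that C8 is a gem-dimethyl carbon without stereochemistry between C1 and C7 and that C9 is a ketone: 3-methylbut-2-enal supplies C7–C8, and C9 serves as the silyloxy carbon of the diene. One catalytic enantioselective cycloaddition closes ring B, sets C1 and C7 and leaves a C9=C5 silyl enol ether for quaternizing C5. The precursor is a (Z)-2-silyloxy-1,3-diene bearing the (S)-lavandulol-derived chain on C5 and a prenyl group on C1. Ring A is closed afterwards by gold catalysis.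

Key step: step 9

Ring atoms are numbered as in the bicyclic target: C1 prenyl bridgehead, C2 C–OMe, C3 C–benzoyl, C4 enone C=O, C5 lavandulyl bridgehead, C6 CH2, C7 CH–prenyl, C8 CMe2, C9 bridging C=O. Lavandulyl = 5-methyl-2-(prop-1-en-2-yl)hex-4-enyl; prenyl = 3-methylbut-2-enyl.

Assumption: the enal binds the boron cation s-trans through its formyl C–H···O contact, so that the (S)-configured catalyst opens the Re face of the enal α-carbon (the later C7); should binding through the α-C–H prevail, the (R)-configured catalyst is the one to take.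

**Route**

Step 1
Reactants: 1 rac-lavandulol
Product: 2 (S)-lavandulol
Conditions: immobilized Candida antarctica lipase B, vinyl acetate, hexane, rt, run past half conversion, chromatography
Reagents that add atoms: none
Why: Lipase-catalysed kinetic resolution by transesterification, in which the enzyme is expected to acylate the (R)-alcohol faster so that the (S)-alcohol stays behind and is separated from the acetate (a second pass can raise its purity); this is where the side-chain stereocentre of the target is taken.

Step 2
Reactants: 2 (S)-lavandulol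
Product: 3 (S)-lavandulyl iodide
Conditions: PPh3, imidazole, I2, CH2Cl2, 0 °C → rt
Reagents that add atoms: iodine, II
Why: Appel-type iodination of the primary alcohol; the stereocentre is not touched.

Step 3
Reactants: 3 (S)-lavandulyl iodide
Product: 4 (4S)-7-methyl-4-(prop-1-en-2-yl)oct-6-enenitrile
Conditions: MeCN, nBuLi, THF, −78 °C; then 3, −78 → 0 °C
Reagents that add atoms: acetonitrile, CC#N
Why: SN2 alkylation of lithioacetonitrile, a small and very nucleophilic carbanion that should outrun elimination at the β-branched primary iodide at low temperature; it adds the two carbons that become C5 and C9.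

Step 4
Reactants: 4 (4S)-7-methyl-4-(prop-1-en-2-yl)oct-6-enenitrile
Product: 6 (4S)-7-methyl-4-(prop-1-en-2-yl)oct-6-enal, via N-aluminio imine 5 (not isolated)
Conditions: iBu2AlH, toluene, −78 °C; then 1 M aq. tartaric acid, 0 °C
Reagents that add atoms: water, O
Why: Partial reduction of the nitrile by the aluminium hydride stops at the N-aluminio imine, which is hydrolysed to the aldehyde on mild acidic work-up.

Step 5
Reactants: 6 (4S)-7-methyl-4-(prop-1-en-2-yl)oct-6-enal
Product: 7 (4R)-7-methyl-2-methylidene-4-(prop-1-en-2-yl)oct-6-enal (same spatial arrangement; the descriptor changes by priority only)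
Conditions: 37% aq. HCHO, pyrrolidine (10 mol%), EtCO2H (10 mol%), iPrOH, 45 °C
Reagents that add atoms: formaldehyde, C=O
Why: Amine-catalysed Mannich-type α-methylenation of the aldehyde (condensation with formaldehyde, then elimination) places the future C6 methylene on C5 with no regiochemical choice.

Step 6
Reactants: 7 (4R)-7-methyl-2-methylidene-4-(prop-1-en-2-yl)oct-6-enal; 8 5-bromo-2-methylpent-2-ene
Product: 10 2-lavandulyl-7-methylocta-1,6-dien-3-ol (carbinol epimers), via homoprenylmagnesium bromide 9 (not isolated)
Conditions: 8, Mg, THF, rt; then 7, THF, −78 → 0 °C; then H2O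
Reagents that add atoms: none
Why: Grignard 1,2-addition to the 2-substituted acrolein; the new carbinol centre forms unselectively and is removed in the next step.

Step 7
Reactants: 10 2-lavandulyl-7-methylocta-1,6-dien-3-ol
Product: 11 2-lavandulyl-7-methylocta-1,6-dien-3-one
Conditions: Dess–Martin periodinane, pyridine, CH2Cl2, 0 °C → rt; used at once
Reagents that add atoms: none
Why: Dess–Martin oxidation of the allylic alcohol under buffered, non-isomerizing conditions gives the α-methylene ketone.

Step 8
Reactants: 11 2-lavandulyl-7-methylocta-1,6-dien-3-one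
Product: 12 (Z)-3-(tert-butyldimethylsilyloxy)-2-lavandulyl-7-methylocta-1,3,6-triene
Conditions: tBuMe2SiOTf, Et3N, CH2Cl2, −78 → 0 °C
Reagents that add atoms: tert-butyldimethylsilyl triflate, CC(C)(C)[Si](C)(C)OS(=O)(=O)C(F)(F)F
Why: Soft enolization of the enone (silyl enol ether formation) can only remove an α′-proton and should give the cross-conjugated 2-silyloxydiene with Z geometry, the C1 side chain lying syn to oxygen and away from the substituted vinyl group, so that it sits outside in the s-cis diene.

Step 9
Reactants: 12 (Z)-3-(tert-butyldimethylsilyloxy)-2-lavandulyl-7-methylocta-1,3,6-triene; 13 3-methylbut-2-enal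
Product: 14 4-(tert-butyldimethylsilyloxy)-5-lavandulyl-2,2-dimethyl-3-prenylcyclohex-4-ene-1-carbaldehyde (formyl cis to prenyl)
Conditions: oxazaborolidinium triflimide from (S)-B-(o-tolyl)-α,α-diphenylprolinol oxazaborolidine (20 mol%) and Tf2NH (18 mol%), 13 (4 equiv), CH2Cl2, −78 → −40 °C
Reagents that add atoms: none
Why: The enal, bound s-trans to the cationic boron, is attacked in a concerted but asynchronous [4+2] transition state in which the enol-ether terminus C1 bonds ahead to the β-carbon C8 and C6 follows onto the α-carbon C7; the closest known reaction type is the oxazaborolidinium-catalysed enantioselective Diels–Alder reaction of 2-silyloxydienes with enals. Ring B closes as a six-membered carbocycle by this intermolecular cycloaddition, both new bonds forming suprafacially across C6=C5–C9=C1. C7 is set by the catalyst, which shields one face of the enal so that the diene adds to the Re face of C7; C1 is set relative to C7 by the endo position of the formyl group together with the Z geometry of the diene, which holds the C1 chain outside and so brings it cis to the formyl group, while the remote side-chain centre leaves the sense to the catalyst. The step needs para regioselectivity, which the C9 silyloxy group (largest HOMO coefficient at C1) and the β-electrophilic enal both favour, and enough reactivity towards a β,β-disubstituted dienophile, which is met by an electron-rich, geometrically pure Z diene held near s-cis by its 2,3-disubstitution, a silyl group sturdy enough for the acidic catalyst, and an excess of the cheap enal. As C8 carries two methyl groups, no stereocentre is at stake at the most hindered new bond.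

Step 10
Reactants: 14 Diels–Alder aldehyde
Product: 15 C7-hydroxymethyl silyl enol ether
Conditions: NaBH4, MeOH/THF, 0 °C
Reagents that add atoms: none
Why: Borohydride reduction of the aldehyde under basic conditions leaves the silyl enol ether and the C7 centre intact and opens an acid-free way to the C7 prenyl group, since acid hydrolysis of an enol-ether homologue would not spare the silyl enol ether.

Step 11
Reactants: 15 C7-hydroxymethyl silyl enol ether
Product: 16 C7-iodomethyl silyl enol ether
Conditions: PPh3, imidazole, I2 (premixed), CH2Cl2, 0 °C → rt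
Reagents that add atoms: iodine, II
Why: Appel-type iodination with the pre-formed, imidazole-buffered phosphine–iodine reagent, so that neither free iodine nor acid meets the silyl enol ether.

Step 12
Reactants: 16 C7-iodomethyl silyl enol ether; 17 1-bromo-2-methylprop-1-ene
Product: 19 C9=C5 tert-butyldimethylsilyl enol ether of 6-lavandulyl-3,3-dimethyl-2,4-diprenylcyclohexanone (prenyl groups cis), via alkylzinc iodide 18 (not isolated)
Conditions: Zn dust, LiCl, THF, 40 °C; then 17, Pd(PPh3)4 (5 mol%), THF, 50 °C
Reagents that add atoms: none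
Why: Zinc insertion into the primary C–I bond and palladium-catalysed Negishi coupling with the alkenyl bromide complete the C7 prenyl group without an SN2 step at the hindered β-branched carbon and without acid or strong base.

Step 13
Reactants: 19 C9=C5 silyl enol ether; 20 3-(trimethylsilyl)prop-2-ynal
Product: 22 C5-[1-hydroxy-3-(trimethylsilyl)prop-2-ynyl] ketone (carbinol epimers), via lithium enolate 21 (not isolated)
Conditions: MeLi, THF, 0 °C → rt; then 20, −78 °C; then H2O
Reagents that add atoms: none
Why: Si–O cleavage by MeLi releases the regiodefined tetrasubstituted lithium enolate, whose aldol addition to the reactive ynal forms the C5–C4 bond; C5 is set by axial attack on the half-chair enolate from the face anti to the equatorial prenyl groups at C1 and C7, giving the chair with the new bond axial, and the carbinol centre is removed by the next oxidation.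

Step 14
Reactants: 22 C5-[1-hydroxy-3-(trimethylsilyl)prop-2-ynyl] ketone
Product: 23 C5-[3-(trimethylsilyl)propynoyl] ketone
Conditions: Dess–Martin periodinane, pyridine, CH2Cl2, 0 °C → rt
Reagents that add atoms: none
Why: Dess–Martin oxidation of the propargylic alcohol gives the ynone; the 1,3-diketone cannot enolize at quaternary C5 and is stable under these neutral conditions.

Step 15
Reactants: 23 C5-[3-(trimethylsilyl)propynoyl] ketone
Product: 24 C5-(3-bromopropynoyl) ketone
Conditions: N-bromosuccinimide (1.05 equiv), AgNO3 (10 mol%), acetone, rt, dark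
Reagents that add atoms: N-bromosuccinimide, O=C1CCC(=O)N1Br
Why: Silver-catalysed bromodesilylation of the alkynylsilane gives the 1-bromoalkyne, which makes C2 a carbon that can later exchange bromide for methoxide; a near-stoichiometric amount of reagent in the dark spares the four alkenes.

Step 16
Reactants: 24 C5-(3-bromopropynoyl) ketone
Product: 25 C9=C1 tert-butyldimethylsilyl enol ether of 24
Conditions: tBuMe2SiOTf, iPr2NEt, CH2Cl2, −78 → 0 °C
Reagents that add atoms: tert-butyldimethylsilyl triflate, CC(C)(C)[Si](C)(C)OS(=O)(=O)C(F)(F)F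
Why: C1–H is the only enolizable position (C5 is quaternary and the ynone has no α-hydrogen), so soft enolization with a hindered, non-nucleophilic amine gives the C9=C1 silyl enol ether; the C1 centre is given up here on purpose and is formed again under tether control in the next step.

Step 17
Reactants: 25 C9=C1 silyl enol ether
Product: 26 2-bromo-5-lavandulyl-8,8-dimethyl-1,7-diprenylbicyclo[3.3.1]non-2-ene-4,9-dione
Conditions: Ph3PAuNTf2 (5 mol%), acetone containing H2O (2 equiv), rt
Reagents that add atoms: none
Why: Cationic gold activates the bromoalkyne and the silyl enol ether attacks the bromine-bearing β-carbon C2 of the ynone in a 6-endo-dig carbocyclization (gold-catalysed Conia-ene-type addition of silyl enol ethers to alkynes), closing ring A; the tether from the axial C5 acyl group allows bond formation only on its own face of C1, which sets C1 with the prenyl group equatorial, and water takes up the silyl group and protonates the vinyl–gold bond at C3.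

Step 18
Reactants: 26 bicyclic β-bromoenone
Product: 27 5-lavandulyl-2-methoxy-8,8-dimethyl-1,7-diprenylbicyclo[3.3.1]non-2-ene-4,9-dione
Conditions: NaOMe (1.1 equiv), MeOH, 0 °C
Reagents that add atoms: sodium methoxide, [Na+].[O-]C
Why: Conjugate addition–elimination of methoxide at C2 (vinylogous acyl substitution) gives the vinylogous ester with the methoxy group on C2 next to C1 and the carbonyl at C4 next to C5, a regiochemistry fixed by the way ring A was built.

Step 19
Reactants: 27 bicyclic β-methoxyenone; 28 benzoyl chloride
Product: 30 CNP0385193.1, via C3-lithio enone 29 (not isolated)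
Conditions: lithium 2,2,6,6-tetramethylpiperidide (from the amine and nBuLi), THF, −78 °C; then 28, −78 → −40 °C
Reagents that add atoms: none
Why: The hindered lithium amide removes the only acidic proton, the vinylic C3–H of the vinylogous ester (both bridgeheads are quaternary), and the vinyllithium is C-acylated by benzoyl chloride; no stereocentre is touched.

**Compound list**

1 | rac-lavandulol | C=C(C)C(CC=C(C)C)CO | starting material
2 | (S)-lavandulol | C=C(C)[C@H](CC=C(C)C)CO | intermediate
3 | (S)-lavandulyl iodide, (S)-1-iodo-5-methyl-2-(prop-1-en-2-yl)hex-4-ene | C=C(C)[C@H](CC=C(C)C)CI | intermediate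
4 | (4S)-7-methyl-4-(prop-1-en-2-yl)oct-6-enenitrile | C=C(C)[C@H](CC=C(C)C)CCC#N | intermediate
5 | N-(diisobutylalumanyl) imine of aldehyde 6 | C=C(C)[C@H](CC=C(C)C)CCC=N[Al](CC(C)C)CC(C)C | intermediate (not isolated)
6 | (4S)-7-methyl-4-(prop-1-en-2-yl)oct-6-enal | C=C(C)[C@H](CC=C(C)C)CCC=O | intermediate
7 | (4R)-7-methyl-2-methylidene-4-(prop-1-en-2-yl)oct-6-enal | C=C(C)[C@H](CC=C(C)C)CC(=C)C=O | intermediate
8 | 5-bromo-2-methylpent-2-ene (homoprenyl bromide) | CC(C)=CCCBr | starting material
9 | (4-methylpent-3-enyl)magnesium bromide | CC(C)=CCC[Mg]Br | intermediate (not isolated)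
10 | 2-lavandulyl-7-methylocta-1,6-dien-3-ol, carbinol epimers, side-chain centre as in 2 | C=C(C)[C@H](CC=C(C)C)CC(=C)C(O)CCC=C(C)C | intermediate
11 | 2-lavandulyl-7-methylocta-1,6-dien-3-one | C=C(C)[C@H](CC=C(C)C)CC(=C)C(=O)CCC=C(C)C | intermediate
12 | (Z)-3-(tert-butyldimethylsilyloxy)-2-lavandulyl-7-methylocta-1,3,6-triene | C=C(C)[C@H](CC=C(C)C)CC(=C)/C(O[Si](C)(C)C(C)(C)C)=C/CC=C(C)C | intermediate
13 | 3-methylbut-2-enal | CC(C)=CC=O | starting material
14 | 4-(tert-butyldimethylsilyloxy)-5-lavandulyl-2,2-dimethyl-3-prenylcyclohex-4-ene-1-carbaldehyde, formyl (C7) cis to prenyl (C1) | C=C(C)[C@H](CC=C(C)C)CC1=C(O[Si](C)(C)C(C)(C)C)[C@H](CC=C(C)C)C(C)(C)[C@H](C=O)C1 | intermediate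
15 | C7-hydroxymethyl analogue of 14 | C=C(C)[C@H](CC=C(C)C)CC1=C(O[Si](C)(C)C(C)(C)C)[C@H](CC=C(C)C)C(C)(C)[C@H](CO)C1 | intermediate
16 | C7-iodomethyl analogue of 14 | C=C(C)[C@H](CC=C(C)C)CC1=C(O[Si](C)(C)C(C)(C)C)[C@H](CC=C(C)C)C(C)(C)[C@H](CI)C1 | intermediate
17 | 1-bromo-2-methylprop-1-ene | CC(C)=CBr | starting material
18 | C7-(iodozinciomethyl) analogue of 14 | C=C(C)[C@H](CC=C(C)C)CC1=C(O[Si](C)(C)C(C)(C)C)[C@H](CC=C(C)C)C(C)(C)[C@H](C[Zn]I)C1 | intermediate (not isolated)
19 | C9=C5 tert-butyldimethylsilyl enol ether of 6-lavandulyl-3,3-dimethyl-2,4-diprenylcyclohexanone, prenyl groups at C1 and C7 cis | C=C(C)[C@H](CC=C(C)C)CC1=C(O[Si](C)(C)C(C)(C)C)[C@H](CC=C(C)C)C(C)(C)[C@H](CC=C(C)C)C1 | intermediate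
20 | 3-(trimethylsilyl)prop-2-ynal | C[Si](C)(C)C#CC=O | starting material
21 | lithium enolate (C9=C5) from 19 | C=C(C)[C@H](CC=C(C)C)CC1=C(O[Li])[C@H](CC=C(C)C)C(C)(C)[C@H](CC=C(C)C)C1 | intermediate (not isolated)
22 | 2-lavandulyl-2-[1-hydroxy-3-(trimethylsilyl)prop-2-ynyl]-5,5-dimethyl-4,6-diprenylcyclohexanone, new C5–C4 bond trans to both prenyl groups, carbinol epimers | C=C(C)[C@H](CC=C(C)C)C[C@@]1(C(O)C#C[Si](C)(C)C)C[C@@H](CC=C(C)C)C(C)(C)[C@@H](CC=C(C)C)C1=O | intermediate
23 | 2-lavandulyl-5,5-dimethyl-4,6-diprenyl-2-[3-(trimethylsilyl)propynoyl]cyclohexanone | C=C(C)[C@H](CC=C(C)C)C[C@@]1(C(=O)C#C[Si](C)(C)C)C[C@@H](CC=C(C)C)C(C)(C)[C@@H](CC=C(C)C)C1=O | intermediate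
24 | 2-(3-bromopropynoyl)-2-lavandulyl-5,5-dimethyl-4,6-diprenylcyclohexanone | C=C(C)[C@H](CC=C(C)C)C[C@@]1(C(=O)C#CBr)C[C@@H](CC=C(C)C)C(C)(C)[C@@H](CC=C(C)C)C1=O | intermediate
25 | C9=C1 tert-butyldimethylsilyl enol ether of 24 | C=C(C)[C@H](CC=C(C)C)C[C@@]1(C(=O)C#CBr)C[C@@H](CC=C(C)C)C(C)(C)C(CC=C(C)C)=C1O[Si](C)(C)C(C)(C)C | intermediate
26 | 2-bromo-5-lavandulyl-8,8-dimethyl-1,7-diprenylbicyclo[3.3.1]non-2-ene-4,9-dione, C7 prenyl equatorial on ring B | C=C(C)[C@H](CC=C(C)C)C[C@@]12C[C@@H](CC=C(C)C)C(C)(C)[C@@](CC=C(C)C)(C1=O)C(Br)=CC2=O | intermediate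
27 | 5-lavandulyl-2-methoxy-8,8-dimethyl-1,7-diprenylbicyclo[3.3.1]non-2-ene-4,9-dione | C=C(C)[C@H](CC=C(C)C)C[C@@]12C[C@@H](CC=C(C)C)C(C)(C)[C@@](CC=C(C)C)(C1=O)C(OC)=CC2=O | intermediate
28 | benzoyl chloride | O=C(Cl)c1ccccc1 | starting material
29 | 3-lithio derivative of 27 | C=C(C)[C@H](CC=C(C)C)C[C@@]12C[C@@H](CC=C(C)C)C(C)(C)[C@@](CC=C(C)C)(C1=O)C(OC)=C([Li])C2=O | intermediate (not isolated)
30 | CNP0385193.1, 3-benzoyl-5-lavandulyl-2-methoxy-8,8-dimethyl-1,7-diprenylbicyclo[3.3.1]non-2-ene-4,9-dione | C=C(C)[C@H](CC=C(C)C)C[C@@]12C[C@@H](CC=C(C)C)C(C)(C)[C@@](CC=C(C)C)(C1=O)C(OC)=C(C(=O)c1ccccc1)C2=O | target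

**Step count and risks**

Total step count: 19. Longest linear sequence: 19 steps (1 → 30); all other partners are commercial.

Steps most likely to fail:

1. Step 9. The β,β-disubstituted enal may add so slowly that protodesilylation of the diene or Mukaiyama-type 1,2-addition overtakes the cycloaddition, and facial control by the catalyst may be incomplete. The fallback is an auxiliary-controlled cycloaddition that sets out from diene 12. The diene is combined with (R)-4-benzyl-3-(3-methylbut-2-enoyl)oxazolidin-2-one F1 (from (R)-4-benzyloxazolidin-2-one, nBuLi and 3-methylbut-2-enoyl chloride) under Me2AlCl in CH2Cl2 at −30 °C. The chelated s-cis imide is a much stronger dienophile, and its benzyl group should direct the diene to the same Re face of C7, with the acyl group endo. The imide cycloadduct F2 is then reduced with LiBH4 in wet Et2O, which removes the auxiliary and gives alcohol 15, where the route is rejoined.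

2. Step 17. The silyl enol ether may be hydrolysed before the C1–C2 bond forms, closure may occur in the 5-exo sense, and the bromoynone may be attacked by the amine during the preceding silylation. The fallback builds ring A by an Effenberger cyclization and sets out from silyl enol ether 19. Malonyl dichloride in Et2O (−20 °C → rt) acylates C5 and then C1 to give 5-lavandulyl-8,8-dimethyl-1,7-diprenylbicyclo[3.3.1]nonane-2,4,9-trione F3. O-Methylation with Me3SiCHN2 in MeOH/toluene gives 27 together with the regioisomeric 4-methoxy-3-en-2-one F4, which is removed by chromatography. The route is rejoined at 27.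

3. Step 13. Cleavage of the hindered Si–O bond by MeLi may be slow or incomplete, the crowded aldolate may revert on warming, and the aldehyde may approach the wrong face. The fallback is a Mukaiyama aldol addition that sets out from 19: the silyl enol ether is used as such with aldehyde 20 and BF3·OEt2 in CH2Cl2 at −78 °C, followed by aqueous work-up. This gives 22 directly, where the route is rejoined; no new compound arises (F0).

Further compounds
F1 | step 9 | (R)-4-benzyl-3-(3-methylbut-2-enoyl)oxazolidin-2-one | CC(C)=CC(=O)N1[C@H](Cc2ccccc2)COC1=O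
F2 | step 9 | imide cycloadduct of 12 and F1, C7 acyl group cis to the C1 prenyl group | C=C(C)[C@H](CC=C(C)C)CC1=C(O[Si](C)(C)C(C)(C)C)[C@H](CC=C(C)C)C(C)(C)[C@H](C(=O)N2[C@H](Cc3ccccc3)COC2=O)C1
F3 | step 17 | 5-lavandulyl-8,8-dimethyl-1,7-diprenylbicyclo[3.3.1]nonane-2,4,9-trione | C=C(C)[C@H](CC=C(C)C)C[C@@]12C[C@@H](CC=C(C)C)C(C)(C)[C@@](CC=C(C)C)(C1=O)C(=O)CC2=O
F4 | step 17 | 5-lavandulyl-4-methoxy-8,8-dimethyl-1,7-diprenylbicyclo[3.3.1]non-3-ene-2,9-dione | C=C(C)[C@H](CC=C(C)C)C[C@@]12C[C@@H](CC=C(C)C)C(C)(C)[C@@](CC=C(C)C)(C1=O)C(=O)C=C2OC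
F0 | step 13 | none | none
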